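**Retrosynthetic overview**

- Ring numbering: C1 carries the side chain, C2 is H, C3 is OMe, C4 is Me, C5 is OMe, C6 is OH. The strategy rests on the 4-methoxyphenol motif of the benzene ring: the free OH on C6 is para to the OMe on C3, the side chain on C1 is ortho to that OH, and the only ring hydrogen (C2) is ortho to the C3 methoxy group.
- This is the substitution pattern a Dötz benzannulation delivers, so the benzene ring (the only ring) is disconnected last. The pieces are a methoxy(β-methoxy-α-methylvinyl)carbene chromium complex (C3, C4, C5), one CO ligand (C6 and its oxygen) and the terminal alkyne of an enyne angelate (C2, C1). Bonds formed: C2–C3, C1–C6, C5–C6.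
- The enyne angelate is cut at the ester (angelic acid, DMAP-free mixed anhydride), at the alkyne–alkene bond (Sonogashira coupling of the enol triflate of a methyl ketone) and at the CH2–CH= bond of the prenyl unit (isobutenyl Grignard opening of methyl (S)-glycidate at its CH2), which supplies the only stereocentre.
- The carbene complex is cut into Cr(CO)6, a methyl cation and a cis-β-methoxyvinyllithium derived from 2-bromo-1,1-dimethoxypropane.
- Order: open-chain side chain first (steps 1–8), carbene complex in parallel (steps 9–11), benzene ring closed in the final step.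

Key step: step 12

Remarks on the chemistry:
- The enol-ether geometry in compounds 17–21 has no bearing on the product, because C5 ends as an aromatic carbon. The Z series is carried because only the vinyllithium with Li cis to OMe resists β-elimination; any E bromide present should simply be lost as propyne in step 10.
- Steps 9–11 are timed so that carbene complex 21 is used fresh in step 12. All chromium compounds are handled under argon.
- Assumption: methyl (S)-glycidate of high enantiomeric purity is used. No step breaks a bond at the carbinol carbon, so its configuration should be carried through unchanged.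

**Route**

Step 1
Reactants: 1 methyl (S)-glycidate; 2 2-methylprop-1-enylmagnesium bromide
Product: 3 methyl (2S)-2-hydroxy-5-methylhex-4-enoate
Conditions: 2 (1.5 equiv), CuI (10 mol %), THF, −40 → −20 °C; aq NH4Cl
Reagents that add atoms: none
Why: Copper-catalysed Grignard opening of a terminal epoxide should occur by SN2 attack at the unhindered CH2 faster than addition to the ester at this temperature; the C–O bond at the stereocentre is not involved, so the (S) configuration is carried over.

Step 2
Reactants: 3 methyl (2S)-2-hydroxy-5-methylhex-4-enoate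
Product: 4 methyl (2S)-2-[(tert-butyldimethylsilyl)oxy]-5-methylhex-4-enoate
Conditions: TBSCl, imidazole, DMF, 0 °C → rt
Reagents that add atoms: tert-butyldimethylsilyl chloride, CC(C)(C)[Si](C)(C)Cl
Why: Imidazole-promoted silylation of a secondary alcohol should mask the hydroxyl for the organometallic and enolate steps that follow.

Step 3
Reactants: 4 methyl (2S)-2-[(tert-butyldimethylsilyl)oxy]-5-methylhex-4-enoate
Product: 5 (2S)-2-[(tert-butyldimethylsilyl)oxy]-N-methoxy-N,5-dimethylhex-4-enamide
Conditions: MeNH(OMe)·HCl, i-PrMgCl, THF, −20 → 0 °C; aq NH4Cl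
Reagents that add atoms: N,O-dimethylhydroxylamine hydrochloride, CNOC.Cl
Why: Direct ester-to-Weinreb-amide conversion by the magnesium amide made in the flask; this weakly basic nucleophile at low temperature should not epimerise the α-silyloxy centre.

Step 4
Reactants: 5 (2S)-2-[(tert-butyldimethylsilyl)oxy]-N-methoxy-N,5-dimethylhex-4-enamide
Product: 7 (3S)-3-[(tert-butyldimethylsilyl)oxy]-6-methylhept-5-en-2-one, via magnesium hemiaminal chelate 6 (not isolated)
Conditions: MeMgBr, THF, 0 °C; aq NH4Cl
Reagents that add atoms: methylmagnesium bromide, C[Mg]Br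
Why: Weinreb ketone synthesis: the N,O-chelated adduct 6 should persist until the quench, so only one methyl group is delivered and the ketone never meets the Grignard reagent.

Step 5
Reactants: 7 (3S)-3-[(tert-butyldimethylsilyl)oxy]-6-methylhept-5-en-2-one
Product: 9 (3S)-3-[(tert-butyldimethylsilyl)oxy]-6-methylhepta-1,5-dien-2-yl trifluoromethanesulfonate, via potassium enolate 8 (not isolated)
Conditions: KN(SiMe3)2, THF, −78 °C; then PhNTf2, −78 → 0 °C
Reagents that add atoms: N-phenylbis(trifluoromethanesulfonimide), O=S(=O)(N(c1ccccc1)S(=O)(=O)C(F)(F)F)C(F)(F)F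
Why: Kinetic deprotonation by the bulky amide should take place at the unhindered methyl group rather than at the silyloxy-bearing methine, and O-sulfonylation of the enolate (enol triflate formation) fixes the terminal alkene without enolising the stereocentre.

Step 6
Reactants: 9 (3S)-3-[(tert-butyldimethylsilyl)oxy]-6-methylhepta-1,5-dien-2-yl trifluoromethanesulfonate; 10 trimethylsilylacetylene
Product: 11 tert-butyldimethyl{[(4S)-7-methyl-3-methylidene-1-(trimethylsilyl)oct-6-en-1-yn-4-yl]oxy}silane
Conditions: Pd(PPh3)4 (5 mol %), CuI (10 mol %), Et3N, THF, rt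
Reagents that add atoms: none
Why: Sonogashira coupling of an alkenyl triflate with a terminal alkyne should proceed at room temperature, and the silyl ether and the prenyl alkene are inert to it.

Step 7
Reactants: 11 tert-butyldimethyl{[(4S)-7-methyl-3-methylidene-1-(trimethylsilyl)oct-6-en-1-yn-4-yl]oxy}silane
Product: 12 (4S)-7-methyl-3-methylideneoct-6-en-1-yn-4-ol
Conditions: Bu4NF (2.5 equiv), THF, 0 °C → rt; H2O work-up, careful concentration (volatile)
Reagents that add atoms: none
Why: Fluoride desilylation should cleave the C(sp)–Si bond at once and the secondary O–Si bond more slowly, freeing alkyne and alcohol together without touching any bond at the stereocentre.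

Step 8
Reactants: 12 (4S)-7-methyl-3-methylideneoct-6-en-1-yn-4-ol; 13 angelic acid, (Z)-2-methylbut-2-enoic acid
Product: 15 (4S)-7-methyl-3-methylideneoct-6-en-1-yn-4-yl (2Z)-2-methylbut-2-enoate, via angelic 2,4,6-trichlorobenzoic anhydride 14 (not isolated)
Conditions: 13, 2,4,6-Cl3C6H2COCl, Et3N, toluene, rt; then 12, toluene, 75 °C
Reagents that add atoms: none
Why: Yamaguchi-type acylation through the mixed anhydride, run without DMAP so that no nucleophilic catalyst can add to the angelate and turn it into the tiglate; the alcohol should attack the less shielded angeloyl carbonyl, and the C–O bond at the stereocentre is retained.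

Step 9
Reactants: 16 2-bromo-1,1-dimethoxypropane
Product: 17 (Z)-2-bromo-1-methoxyprop-1-ene (Br cis to OMe)
Conditions: Me3SiOTf, i-Pr2NEt, CH2Cl2, −20 °C → rt; fractional distillation
Reagents that add atoms: none
Why: Silyl triflate ionises the acetal to an oxocarbenium ion and the hindered amine removes the only available neighbouring proton (on C2), an acetal-to-enol-ether elimination that can give only the 2-bromo enol ether; the Z isomer is enriched by distillation.

Step 10
Reactants: 17 (Z)-2-bromo-1-methoxyprop-1-ene; 18 chromium hexacarbonyl, Cr(CO)6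
Product: 20 lithium pentacarbonyl[(2Z)-3-methoxy-2-methylprop-2-enoyl]chromate, via cis-β-methoxyvinyllithium 19 (not isolated)
Conditions: t-BuLi (2 equiv), Et2O, −78 °C; then Cr(CO)6, Et2O/THF, −78 → 0 °C; evaporate, use crude
Reagents that add atoms: tert-butyllithium, [Li]C(C)(C)C
Why: Bromine–lithium exchange should proceed with retention to a vinyllithium whose cis methoxy group chelates lithium and cannot undergo anti-elimination, and this nucleophile adds to a CO ligand of Cr(CO)6 (first stage of the Fischer carbene synthesis).

Step 11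
Reactants: 20 lithium pentacarbonyl[(2Z)-3-methoxy-2-methylprop-2-enoyl]chromate
Product: 21 pentacarbonyl[(2Z)-1,3-dimethoxy-2-methylprop-2-en-1-ylidene]chromium, i.e. (CO)5Cr=C(OMe)–C(CH3)=CH(OMe)
Conditions: Me3OBF4, CH2Cl2, 0 °C → rt; quick filtration through silica under Ar, store cold
Reagents that add atoms: trimethyloxonium tetrafluoroborate, C[O+](C)C.F[B-](F)(F)F
Why: O-Methylation of the acyl chromate by the hard oxonium salt (second stage of the Fischer carbene synthesis) should give the neutral methoxycarbene complex.

Step 12
Reactants: 21 pentacarbonyl[(2Z)-1,3-dimethoxy-2-methylprop-2-en-1-ylidene]chromium; 15 (4S)-7-methyl-3-methylideneoct-6-en-1-yn-4-yl (2Z)-2-methylbut-2-enoate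
Product: 23 (3S)-2-(2-hydroxy-3,5-dimethoxy-4-methylphenyl)-6-methylhepta-1,5-dien-3-yl (2Z)-2-methylbut-2-enoate (CNP0152319.1), via arene tricarbonylchromium complex 22 (not isolated)
Conditions: 21 (1.5 equiv), degassed THF, 50–55 °C, Ar; then FeCl3 in DMF, 0 °C → rt
Reagents that add atoms: none
Why: Thermal loss of one CO from 21 lets the terminal alkyne of 15 coordinate and insert into the Cr=C bond with its CH carbon bonding to the carbene carbon (C2–C3); CO insertion then gives a chromium-bound dienylketene (C1–C6), the ketene carbon closes onto the methoxy-bearing vinyl carbon (C5–C6), and a hydrogen shift from C5 to oxygen gives the phenol as its Cr(CO)3 complex 22, from which FeCl3 removes the metal. The closest known reaction type is the Dötz benzannulation of alkenyl(methoxy)carbene chromium complexes with terminal alkynes and conjugated enynes, which gives 4-methoxyphenols. The benzene ring is closed by a six-electron electrocyclisation of the dienylketene, a formal [3+2+1] assembly of three carbene-derived carbons, two alkyne carbons and one CO. No stereocentre is created: the (S) carbinol carbon is a spectator under neutral conditions near 50 °C, and the enol-ether geometry of 21 disappears when C5 becomes aromatic. The step needs regioselective alkyne insertion, which the size difference between H and the branched alkenyl substituent should secure by placing the larger group next to the CO-derived C6. It also needs reaction at the alkyne rather than at the three alkenes, and phenol formation rather than five-membered-ring products; the terminal alkyne inserts far faster than any alkene, alkenyl complexes in THF favour CO insertion, and only the carbene-derived vinyl group can reach a six-membered closure with the ketene carbon.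

**Compound list**

1 | methyl (S)-glycidate | COC(=O)[C@@H]1CO1 | starting material
2 | 2-methylprop-1-enylmagnesium bromide | CC(C)=C[Mg]Br | starting material
3 | methyl (2S)-2-hydroxy-5-methylhex-4-enoate | COC(=O)[C@H](CC=C(C)C)O | intermediate
4 | methyl (2S)-2-[(tert-butyldimethylsilyl)oxy]-5-methylhex-4-enoate | COC(=O)[C@H](CC=C(C)C)O[Si](C)(C)C(C)(C)C | intermediate
5 | (2S)-2-[(tert-butyldimethylsilyl)oxy]-N-methoxy-N,5-dimethylhex-4-enamide | CON(C)C(=O)[C@H](CC=C(C)C)O[Si](C)(C)C(C)(C)C | intermediate
6 | bromomagnesium alkoxide of the tetrahedral methyl adduct of 5 (N,O-chelated hemiaminal, not isolated) | CON(C)C(C)(O[Mg]Br)[C@H](CC=C(C)C)O[Si](C)(C)C(C)(C)C | intermediate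
7 | (3S)-3-[(tert-butyldimethylsilyl)oxy]-6-methylhept-5-en-2-one | CC(=O)[C@H](CC=C(C)C)O[Si](C)(C)C(C)(C)C | intermediate
8 | potassium (3S)-3-[(tert-butyldimethylsilyl)oxy]-6-methylhepta-1,5-dien-2-olate (not isolated) | [K+].[O-]C(=C)[C@H](CC=C(C)C)O[Si](C)(C)C(C)(C)C | intermediate
9 | (3S)-3-[(tert-butyldimethylsilyl)oxy]-6-methylhepta-1,5-dien-2-yl trifluoromethanesulfonate | C=C(OS(=O)(=O)C(F)(F)F)[C@H](CC=C(C)C)O[Si](C)(C)C(C)(C)C | intermediate
10 | trimethylsilylacetylene | C#C[Si](C)(C)C | starting material
11 | tert-butyldimethyl{[(4S)-7-methyl-3-methylidene-1-(trimethylsilyl)oct-6-en-1-yn-4-yl]oxy}silane | C=C(C#C[Si](C)(C)C)[C@H](CC=C(C)C)O[Si](C)(C)C(C)(C)C | intermediate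
12 | (4S)-7-methyl-3-methylideneoct-6-en-1-yn-4-ol | C=C(C#C)[C@H](CC=C(C)C)O | intermediate
13 | angelic acid, (Z)-2-methylbut-2-enoic acid | C/C=C(/C)C(=O)O | starting material
14 | (Z)-2-methylbut-2-enoic 2,4,6-trichlorobenzoic anhydride (not isolated) | C/C=C(/C)C(=O)OC(=O)c1c(Cl)cc(Cl)cc1Cl | intermediate
15 | (4S)-7-methyl-3-methylideneoct-6-en-1-yn-4-yl (2Z)-2-methylbut-2-enoate | C=C(C#C)[C@H](CC=C(C)C)OC(=O)/C(C)=C\C | intermediate
16 | 2-bromo-1,1-dimethoxypropane | CC(Br)C(OC)OC | starting material
17 | (Z)-2-bromo-1-methoxyprop-1-ene | CO/C=C(/C)Br | intermediate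
18 | chromium hexacarbonyl | O=C=[Cr](=C=O)(=C=O)(=C=O)(=C=O)=C=O | starting material
19 | (1-methoxyprop-1-en-2-yl)lithium with Li cis to OMe (not isolated) | CO/C=C(/C)[Li] | intermediate
20 | lithium pentacarbonyl[(2Z)-3-methoxy-2-methylprop-2-enoyl]chromate | [Li+].CO/C=C(/C)C([O-])=[Cr](=C=O)(=C=O)(=C=O)(=C=O)=C=O | intermediate
21 | pentacarbonyl[(2Z)-1,3-dimethoxy-2-methylprop-2-en-1-ylidene]chromium | CO/C=C(/C)C(OC)=[Cr](=C=O)(=C=O)(=C=O)(=C=O)=C=O | intermediate
22 | tricarbonylchromium complex of 23, Cr(CO)3 bound η6 to the benzene ring (written as arene plus Cr(CO)3 fragment, not isolated) | C=C(c1cc(OC)c(C)c(OC)c1O)[C@H](CC=C(C)C)OC(=O)/C(C)=C\C.O=C=[Cr](=C=O)=C=O | intermediate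
23 | (3S)-2-(2-hydroxy-3,5-dimethoxy-4-methylphenyl)-6-methylhepta-1,5-dien-3-yl (2Z)-2-methylbut-2-enoate | C=C(c1cc(OC)c(C)c(OC)c1O)[C@H](CC=C(C)C)OC(=O)/C(C)=C\C | target

**Step count**

Total: 12 steps. Longest linear sequence: 9 steps (steps 1–8, then step 12). The carbene branch is 3 steps (9–11) and joins in step 12.

**Steps most likely to fail, with fallbacks**

1. Step 12. After alkyne insertion, the electron-rich, β-methoxy-substituted vinylcarbene may cyclise without taking up CO and give five-membered-ring products. The ring closure, with the methoxy group pointing inward, may also be slow enough that the complex decomposes first.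

   The fallback drops the benzannulation and joins a ready-made arene to the side chain by Suzuki coupling. It sets out from vinyl triflate 9 and returns at target 23.
   - 2,4-Dimethoxy-3-methylbenzaldehyde F1 (bought) is oxidised with mCPBA in CH2Cl2 (Baeyer–Villiger) to 2,4-dimethoxy-3-methylphenyl formate F2.
   - Methanolysis (K2CO3, MeOH) gives 2,4-dimethoxy-3-methylphenol F3.
   - Bromination ortho to the hydroxyl (NBS, cat. i-Pr2NH, CH2Cl2, 0 °C; the para position is blocked) gives 6-bromo-2,4-dimethoxy-3-methylphenol F4.
   - Silylation (i-Pr3SiOTf, 2,6-lutidine) gives (6-bromo-2,4-dimethoxy-3-methylphenoxy)tri(propan-2-yl)silane F5.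
   - Miyaura borylation (B2pin2, PdCl2(dppf), KOAc, dioxane, 85 °C) gives the aryl pinacol boronate F6.
   - Suzuki coupling of F6 with 9 (PdCl2(dppf), K3PO4, dioxane–H2O, 60 °C) gives the doubly silylated aryl diene F7.
   - Camphorsulfonic acid in MeOH/CH2Cl2 cleaves the alkyl TBS ether selectively, leaving the aryl silyl ether, to give the secondary alcohol F8.
   - Acylation with mixed anhydride 14 under the conditions of step 8 gives the O-silylated angelate F9.
   - Bu4NF buffered with AcOH in THF at 0 °C frees the phenol and gives 23.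

2. Step 10. The vinyllithium may lose lithium methoxide (β-elimination to propyne), or the exchange may be incomplete, so that little acyl chromate is formed.

   The fallback builds the acyl chromate from an acid chloride and a pentacarbonylchromate dianion, with no organolithium. It sets out from Cr(CO)6 18 and returns at target 23 through step 12.
   - (E)-3-Methoxy-2-methylprop-2-enoic acid F10 (bought) is converted with oxalyl chloride and cat. DMF in CH2Cl2 into (E)-3-methoxy-2-methylprop-2-enoyl chloride F11.
   - 18 is reduced with potassium graphite C8K in THF at −78 °C to dipotassium pentacarbonylchromate F12.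
   - Acylation of F12 by F11 at −78 °C gives potassium pentacarbonyl[(2E)-3-methoxy-2-methylprop-2-enoyl]chromate F13.
   - Me3OBF4 methylates F13 to pentacarbonyl[(2E)-1,3-dimethoxy-2-methylprop-2-en-1-ylidene]chromium F14.
   - F14 replaces 21 in step 12 and should give the same arene 23, since the geometry at C5 is lost on aromatisation. Its methoxy group points outward during ring closure.

3. Step 5. Deprotonation may occur in part at the silyloxy-bearing methine. That would give the more substituted enol triflate and erode the enantiomeric purity of recovered and converted material.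

   The fallback introduces the alkyne before the methylene group and needs no ketone enolate. It sets out from Weinreb amide 5 and returns at silyl enyne 11.
   - Lithium (trimethylsilyl)acetylide F15 (from 10 and n-BuLi, THF, −78 °C) is added to 5 to give (4S)-4-[(tert-butyldimethylsilyl)oxy]-7-methyl-1-(trimethylsilyl)oct-6-en-1-yn-3-one F16.
   - Wittig methylenation (Ph3P=CH2 from Ph3PCH3Br and KN(SiMe3)2, THF, −78 → 0 °C) converts the ketone into the 1,1-disubstituted alkene of 11. The silyl group on the alkyne terminus hinders conjugate addition, and the low temperature limits enolisation.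

**Further compounds**

F1 | step 12 | 2,4-dimethoxy-3-methylbenzaldehyde (bought) | COc1ccc(C=O)c(OC)c1C
F2 | step 12 | 2,4-dimethoxy-3-methylphenyl formate | COc1ccc(OC=O)c(OC)c1C
F3 | step 12 | 2,4-dimethoxy-3-methylphenol | COc1ccc(O)c(OC)c1C
F4 | step 12 | 6-bromo-2,4-dimethoxy-3-methylphenol | COc1cc(Br)c(O)c(OC)c1C
F5 | step 12 | (6-bromo-2,4-dimethoxy-3-methylphenoxy)tri(propan-2-yl)silane | COc1cc(Br)c(O[Si](C(C)C)(C(C)C)C(C)C)c(OC)c1C
F6 | step 12 | [2,4-dimethoxy-3-methyl-6-(4,4,5,5-tetramethyl-1,3,2-dioxaborolan-2-yl)phenoxy]tri(propan-2-yl)silane | COc1cc(B2OC(C)(C)C(C)(C)O2)c(O[Si](C(C)C)(C(C)C)C(C)C)c(OC)c1C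
F7 | step 12 | tert-butyl{[(3S)-2-(3,5-dimethoxy-4-methyl-2-{[tri(propan-2-yl)silyl]oxy}phenyl)-6-methylhepta-1,5-dien-3-yl]oxy}dimethylsilane | C=C(c1cc(OC)c(C)c(OC)c1O[Si](C(C)C)(C(C)C)C(C)C)[C@H](CC=C(C)C)O[Si](C)(C)C(C)(C)C
F8 | step 12 | (3S)-2-(3,5-dimethoxy-4-methyl-2-{[tri(propan-2-yl)silyl]oxy}phenyl)-6-methylhepta-1,5-dien-3-ol | C=C(c1cc(OC)c(C)c(OC)c1O[Si](C(C)C)(C(C)C)C(C)C)[C@H](CC=C(C)C)O
F9 | step 12 | (3S)-2-(3,5-dimethoxy-4-methyl-2-{[tri(propan-2-yl)silyl]oxy}phenyl)-6-methylhepta-1,5-dien-3-yl (2Z)-2-methylbut-2-enoate | C=C(c1cc(OC)c(C)c(OC)c1O[Si](C(C)C)(C(C)C)C(C)C)[C@H](CC=C(C)C)OC(=O)/C(C)=C\C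
F10 | step 10 | (E)-3-methoxy-2-methylprop-2-enoic acid (bought) | CO/C=C(\C)C(=O)O
F11 | step 10 | (E)-3-methoxy-2-methylprop-2-enoyl chloride | CO/C=C(\C)C(=O)Cl
F12 | step 10 | dipotassium pentacarbonylchromate, K2Cr(CO)5 | [K+].[K+].O=C=[Cr-2](=C=O)(=C=O)(=C=O)=C=O
F13 | step 10 | potassium pentacarbonyl[(2E)-3-methoxy-2-methylprop-2-enoyl]chromate | [K+].CO/C=C(\C)C([O-])=[Cr](=C=O)(=C=O)(=C=O)(=C=O)=C=O
F14 | step 10 | pentacarbonyl[(2E)-1,3-dimethoxy-2-methylprop-2-en-1-ylidene]chromium | CO/C=C(\C)C(OC)=[Cr](=C=O)(=C=O)(=C=O)(=C=O)=C=O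
F15 | step 5 | lithium (trimethylsilyl)acetylide | [Li]C#C[Si](C)(C)C
F16 | step 5 | (4S)-4-[(tert-butyldimethylsilyl)oxy]-7-methyl-1-(trimethylsilyl)oct-6-en-1-yn-3-one | C[Si](C)(C)C#CC(=O)[C@H](CC=C(C)C)O[Si](C)(C)C(C)(C)C
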